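**Plan**

1. Numbering (germacrane): ring carbons C1–C10; C8 carries the lactone oxygen, C7 the lactone α-carbon C11 (C12 = C=O, C13 = CH2), C6 and C15 (on C4) the two isovalerates, C3 the free OH, C14 the methyl on C10.
2. Retrosynthesis: C3 carbinol ← ketone (CBS); ring bond C3–C4 ← vinyl iodide + aldehyde (Nozaki–Hiyama–Kishi); C13 ← CH2O; then the two lactone bonds O–C8 and C11–C7 are cut together; C5–C6 ← asymmetric alkynylation; C8–C9 ← allyl–alkynyl coupling.
3. Enabling feature: O6 sits on the carbon next to C7 of an (E)-C7=C8 alkene. A malonate half-ester on O6 therefore holds its central carbon (future C11) 5-exo to C7 and its free CO2H within reach of C8. One oxidative radical double annulation closes the temporary lactone A (O6–CO–C11–C7–C6) and the target lactone B (O8–C12–C11–C7–C8).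
4. Helpers out: lactone A is opened selectively (O6 is the better leaving group), its carbonyl leaves as CO2 when C13 enters, and O6 is freed for its isovalerate.
5. Forward order: chain C3→C9 with (E)-C1=C10 and (E)-C7=C8 → C6 carbinol → tether → lactones A and B → vinyl iodide → lactone A removed, methylene and esters on → ten-membered ring → C3.
6. Stereochemistry: C6 from ligand-controlled alkynylation; C7, C11 and C8 relayed from C6 in the key step; (E)-C4=C5 from syn-hydrostannation; (E)-C1=C10 from SeO2 oxidation; C3 from CBS reduction.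

Key step: step 9

Remark: (R,R)-ProPhenol is taken as the ligand enantiomer that gives the (S)-carbinol 10; if the facial sense were the opposite, its mirror image would be used.
Remark: compounds 1, 5, 9 and all reagents are taken as commercial.

**Route**

Step 1
Reactants: 1 4-methylpent-3-en-1-ol
Product: 2 TBDPS ether of 1
Conditions: TBDPSCl, imidazole, CH2Cl2, 0 °C to rt
Reagents that add atoms: tert-butyl(chloro)diphenylsilane, CC(C)(C)[Si](Cl)(c1ccccc1)c1ccccc1
Why: Imidazole-promoted silylation protects the primary alcohol that later becomes the C3 aldehyde; no stereocenter is involved.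

Step 2
Reactants: 2 TBDPS ether of 1
Product: 3 (E)-5-[(tert-butyldiphenylsilyl)oxy]-2-methylpent-2-en-1-ol
Conditions: SeO2 (cat.), t-BuOOH, CH2Cl2, rt
Reagents that add atoms: tert-butyl hydroperoxide, CC(C)(C)OO
Why: Riley allylic oxidation (ene reaction then [2,3]-sigmatropic shift) attacks the methyl trans to the chain of the trisubstituted alkene, which fixes the (E)-C1=C10 geometry.

Step 3
Reactants: 3 (E)-allylic alcohol
Product: 4 (E)-allylic bromide
Conditions: CBr4, PPh3, CH2Cl2, 0 °C
Reagents that add atoms: tetrabromomethane, BrC(Br)(Br)Br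
Why: Appel bromination of a primary allylic alcohol at low temperature should proceed without allylic transposition, so the (E)-alkene is kept.

Step 4
Reactants: 4 (E)-allylic bromide; 5 prop-2-yn-1-ol
Product: 6 (E)-8-[(tert-butyldiphenylsilyl)oxy]-5-methyloct-5-en-2-yn-1-ol
Conditions: 5, EtMgBr (2.1 equiv), THF, 0 °C; CuI (cat.); then 4, rt
Reagents that add atoms: none
Why: Copper-catalysed SN2 coupling of the alkynyl Grignard (dianion of propargyl alcohol) with the primary allylic bromide forms C8–C9 at the unhindered CH2 terminus and leaves the (E)-alkene untouched.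

Step 5
Reactants: 6 skipped enynol
Product: 7 (2E,5E)-8-[(tert-butyldiphenylsilyl)oxy]-5-methylocta-2,5-dien-1-ol
Conditions: NaAlH2(OCH2CH2OMe)2, THF, 0 °C to rt; Rochelle salt work-up
Reagents that add atoms: none
Why: Hydroxyl-directed trans-hydroalumination of the propargylic alcohol gives only the (E)-allylic alcohol, which sets the (E)-C7=C8 geometry.

Step 6
Reactants: 7 (2E,5E)-dienol
Product: 8 (2E,5E)-8-[(tert-butyldiphenylsilyl)oxy]-5-methylocta-2,5-dienal
Conditions: MnO2, CH2Cl2, rt
Reagents that add atoms: none
Why: MnO2 oxidises allylic alcohols selectively under neutral conditions, so the skipped diene should not be drawn into conjugation.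

Step 7
Reactants: 8 (2E,5E)-dienal; 9 tert-butyldimethyl(prop-2-yn-1-yloxy)silane
Product: 10 (4S,5E,8E)-1-[(tert-butyldimethylsilyl)oxy]-11-[(tert-butyldiphenylsilyl)oxy]-8-methylundeca-5,8-dien-2-yn-4-ol
Conditions: Me2Zn, (R,R)-ProPhenol [2,6-bis{[(R)-2-(hydroxydiphenylmethyl)pyrrolidin-1-yl]methyl}-4-methylphenol] (20 mol%), Ph3PO, toluene, 0 °C
Reagents that add atoms: none
Why: Catalytic asymmetric alkynylation of an enal by the dinuclear zinc–ProPhenol complex forms C5–C6 and sets the C6 carbinol, because the zinc alkynyl is delivered to one face of the catalyst-bound aldehyde.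

Step 8
Reactants: 10 (S)-enynol
Product: 11 hydrogen malonate (half-ester) of 10
Conditions: Meldrum's acid, toluene, 100 °C
Reagents that add atoms: Meldrum's acid (2,2-dimethyl-1,3-dioxane-4,6-dione), CC1(C)OC(=O)CC(=O)O1
Why: Thermal cycloreversion of Meldrum's acid to the acylketene and capture by the alcohol gives the malonate half-ester without a coupling reagent; the C6 stereocenter is not touched.

Step 9
Reactants: 11 hydrogen malonate of 10
Product: 13 cis-fused bis-lactone (lactones A and B), via lactone A C8 radical 12 (not isolated)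
Conditions: Mn(OAc)3·2H2O (2.2 equiv), KOAc, degassed AcOH, 50 °C
Reagents that add atoms: none
Why: Trivalent manganese forms the manganese enolate of the malonate and oxidises it to the C11 malonyl radical, which adds 5-exo-trig to C7 of the (E)-C7=C8 alkene (lactone A, the tether ring on O6); the C8 radical 12 is then oxidised by a second equivalent with capture by the free carboxylate (lactone B, five-membered C–O closure), so C11–C7 and O–C8 form in one flask. The closest known reaction type is the Mn(OAc)3-mediated oxidative free-radical lactone annulation, in its double-annulation form that turns unsaturated malonic acid derivatives and allylic malonates into fused bis-γ-lactones. C7 is set from C6: in the chair-like 5-exo transition state the alkynyl group on C6 sits pseudo-equatorial, which puts C5 and C8 trans on lactone A. C11 is set by the cis fusion that two five-membered rings require, and C8 is set in the C–O bond-forming step with the C9 chain on the convex face, the trans β,γ relation that this lactonisation also favours with simple alkenes. The step needs alkene over alkyne and C7=C8 over C1=C10: the electrophilic malonyl radical should prefer the alkene to the internal alkyne (which would give a vinyl radical), only C7 is in 5-exo reach, and the C8 radical has no allowed ring closure onto C1=C10.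

Step 10
Reactants: 13 bis-lactone
Product: 14 bis-lactone with free C15–OH
Conditions: HF·pyridine, THF, 0 °C
Reagents that add atoms: none
Why: Fluoride-mediated desilylation removes the primary TBS ether much faster than the primary TBDPS ether, and the acidic medium leaves both lactones intact.

Step 11
Reactants: 14 propargylic alcohol bis-lactone
Product: 16 (E)-vinyl iodide bis-lactone, via vinylstannane 15 (not isolated)
Conditions: Bu3SnH, PdCl2(PPh3)2 (cat.), THF, 0 °C; then I2, CH2Cl2, 0 °C
Reagents that add atoms: iodine, II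
Why: Palladium-catalysed syn-hydrostannation of a propargylic alcohol puts tin on C4 (next to the free CH2OH and away from the branched, acylated C6), and iododestannylation with retention gives the C4 iodide with C15 cis to C6, the geometry of the ring alkene.

Step 12
Reactants: 16 vinyl iodide bis-lactone
Product: 18 α-methylene lactone B diol, via hydroxy acid 17 (not isolated)
Conditions: LiOH, THF–H2O, 0 °C; then 37% aq. CH2O, Et2NH, AcOH, NaOAc, 60 °C
Reagents that add atoms: formaldehyde, C=O
Why: Hydroxide deprotonates C11–H and the malonate enolate expels the better leaving group (the allylic O6 alkoxide, E1cB), so lactone A opens and lactone B stays; the freed malonic half-acid 17 then undergoes decarboxylative Mannich methylenation, in which the former tether carbonyl leaves as CO2 and C13 enters.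

Step 13
Reactants: 18 α-methylene lactone diol
Product: 19 6,15-bis(3-methylbutanoate)
Conditions: isovaleric anhydride, Et3N, DMAP (cat.), CH2Cl2, 0 °C to rt
Reagents that add atoms: 3-methylbutanoic anhydride, CC(C)CC(=O)OC(=O)CC(C)C
Why: DMAP-catalysed acylation esterifies the only two free hydroxyls (O6 and O15) in one operation, and acylation of O6 also blocks lactone migration from O8 to O6.

Step 14
Reactants: 19 bis-isovalerate
Product: 20 primary alcohol at C3
Conditions: HF·pyridine, THF, rt
Reagents that add atoms: none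
Why: Fluoride cleaves the remaining TBDPS ether under acidic conditions that the esters, the α-methylene lactone and the vinyl iodide should tolerate.

Step 15
Reactants: 20 primary alcohol
Product: 21 C3 aldehyde
Conditions: Dess–Martin periodinane, NaHCO3, CH2Cl2, 0 °C; used at once
Reagents that add atoms: none
Why: Buffered Dess–Martin oxidation should give the β,γ-unsaturated aldehyde without moving the C1=C10 alkene into conjugation.

Step 16
Reactants: 21 iodo aldehyde
Product: 22 ten-membered carbinol (C3 epimers)
Conditions: CrCl2 (excess), NiCl2 (cat.), DMSO–THF, rt, high dilution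
Reagents that add atoms: none
Why: Intramolecular Nozaki–Hiyama–Kishi reaction: nickel inserts into the vinyl C–I bond, transmetalation gives an alkenylchromium that adds only to the aldehyde with retention of alkene geometry and closes the ring at C3–C4; C3 forms without control here and is set in steps 17 and 18.

Step 17
Reactants: 22 carbinol epimers
Product: 23 ten-membered enone (3-oxo)
Conditions: Dess–Martin periodinane, NaHCO3, CH2Cl2, 0 °C
Reagents that add atoms: none
Why: Dess–Martin oxidation of the allylic alcohol converges both C3 epimers on one enone under neutral conditions.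

Step 18
Reactants: 23 enone
Product: 24 target, (3R,6R,7R,8S)-3-hydroxy-6,15-bis(3-methylbutanoyloxy)germacra-1(10)E,4E,11(13)-trien-12,8-olide
Conditions: (S)-2-methyl-CBS-oxazaborolidine [(S)-1-methyl-3,3-diphenyltetrahydro-1H,3H-pyrrolo[1,2-c][1,3,2]oxazaborole], catecholborane, toluene, −78 °C
Reagents that add atoms: none
Why: Corey–Bakshi–Shibata reduction: the ketone binds to boron anti to its larger alkenyl (C4) side and hydride is delivered from the coordinated borane to give the (3R)-carbinol, and catecholborane at −78 °C should leave the α-methylene lactone and the esters alone.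

**Compound list**

1 | 4-methylpent-3-en-1-ol | CC(C)=CCCO | starting material
2 | tert-butyl[(4-methylpent-3-en-1-yl)oxy]diphenylsilane | CC(C)=CCCO[Si](c1ccccc1)(c1ccccc1)C(C)(C)C | intermediate
3 | (E)-5-[(tert-butyldiphenylsilyl)oxy]-2-methylpent-2-en-1-ol | OC/C(C)=C/CCO[Si](c1ccccc1)(c1ccccc1)C(C)(C)C | intermediate
4 | (E)-[(5-bromo-4-methylpent-3-en-1-yl)oxy](tert-butyl)diphenylsilane | BrC/C(C)=C/CCO[Si](c1ccccc1)(c1ccccc1)C(C)(C)C | intermediate
5 | prop-2-yn-1-ol | C#CCO | starting material
6 | (E)-8-[(tert-butyldiphenylsilyl)oxy]-5-methyloct-5-en-2-yn-1-ol | OCC#CC/C(C)=C/CCO[Si](c1ccccc1)(c1ccccc1)C(C)(C)C | intermediate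
7 | (2E,5E)-8-[(tert-butyldiphenylsilyl)oxy]-5-methylocta-2,5-dien-1-ol | OC/C=C/C/C(C)=C/CCO[Si](c1ccccc1)(c1ccccc1)C(C)(C)C | intermediate
8 | (2E,5E)-8-[(tert-butyldiphenylsilyl)oxy]-5-methylocta-2,5-dienal | O=C/C=C/C/C(C)=C/CCO[Si](c1ccccc1)(c1ccccc1)C(C)(C)C | intermediate
9 | tert-butyldimethyl(prop-2-yn-1-yloxy)silane | C#CCO[Si](C)(C)C(C)(C)C | starting material
10 | (4S,5E,8E)-1-[(tert-butyldimethylsilyl)oxy]-11-[(tert-butyldiphenylsilyl)oxy]-8-methylundeca-5,8-dien-2-yn-4-ol | CC(C)(C)[Si](C)(C)OCC#C[C@@H](O)/C=C/C/C(C)=C/CCO[Si](c1ccccc1)(c1ccccc1)C(C)(C)C | intermediate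
11 | hydrogen malonate of 10 (O6–CO–CH2–CO2H; configuration of 10) | CC(C)(C)[Si](C)(C)OCC#C[C@@H](OC(=O)CC(=O)O)/C=C/C/C(C)=C/CCO[Si](c1ccccc1)(c1ccccc1)C(C)(C)C | intermediate
12 | lactone A (on O6) with a secondary radical at C8 and the free C12 acid; C5 and C8 trans on the ring | O=C1O[C@H](C#CCO[Si](C)(C)C(C)(C)C)[C@@H]([CH]C/C(C)=C/CCO[Si](c2ccccc2)(c2ccccc2)C(C)(C)C)C1C(=O)O | intermediate
13 | cis-fused bis-lactone (3,7-dioxabicyclo[3.3.0]octane-2,8-dione): lactone A = O6–CO–C11–C7–C6 with the 3-(TBS-oxy)prop-1-ynyl group on C6 trans to C8; lactone B = O8–C12–C11–C7–C8 with the (E)-5-(TBDPS-oxy)-2-methylpent-2-enyl chain on C8 on the convex face | O=C1O[C@H](C#CCO[Si](C)(C)C(C)(C)C)[C@@H]2[C@H]1C(=O)O[C@H]2C/C(C)=C/CCO[Si](c3ccccc3)(c3ccccc3)C(C)(C)C | intermediate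
14 | bis-lactone 13 with the TBS group removed (free C15–OH) | O=C1O[C@H](C#CCO)[C@@H]2[C@H]1C(=O)O[C@H]2C/C(C)=C/CCO[Si](c3ccccc3)(c3ccccc3)C(C)(C)C | intermediate
15 | C4-tributylstannyl alkene of 14 (tin on C4, H on C5, C15 cis to C6) | O=C1O[C@H](/C=C(\CO)[Sn](CCCC)(CCCC)CCCC)[C@@H]2[C@H]1C(=O)O[C@H]2C/C(C)=C/CCO[Si](c3ccccc3)(c3ccccc3)C(C)(C)C | intermediate
16 | (E)-vinyl iodide bis-lactone (iodine on C4, CH2OH cis to C6) | O=C1O[C@H](/C=C(\CO)I)[C@@H]2[C@H]1C(=O)O[C@H]2C/C(C)=C/CCO[Si](c3ccccc3)(c3ccccc3)C(C)(C)C | intermediate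
17 | hydroxy acid: lactone B with CO2H on C11 (C11 epimers), free C6–OH and C15–OH | O=C(O)C1C(=O)O[C@@H](C/C(C)=C/CCO[Si](c2ccccc2)(c2ccccc2)C(C)(C)C)[C@@H]1[C@H](O)/C=C(\CO)I | intermediate
18 | α-methylene lactone B (trans-β,γ) with free C6–OH and C15–OH, C4 vinyl iodide, C3–OTBDPS | C=C1C(=O)O[C@@H](C/C(C)=C/CCO[Si](c2ccccc2)(c2ccccc2)C(C)(C)C)[C@@H]1[C@H](O)/C=C(\CO)I | intermediate
19 | 6,15-bis(3-methylbutanoate) of 18 | C=C1C(=O)O[C@@H](C/C(C)=C/CCO[Si](c2ccccc2)(c2ccccc2)C(C)(C)C)[C@@H]1[C@H](OC(=O)CC(C)C)/C=C(\COC(=O)CC(C)C)I | intermediate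
20 | primary alcohol (C3–OH) from 19 | C=C1C(=O)O[C@@H](C/C(C)=C/CCO)[C@@H]1[C@H](OC(=O)CC(C)C)/C=C(\COC(=O)CC(C)C)I | intermediate
21 | C3 aldehyde from 20 | C=C1C(=O)O[C@@H](C/C(C)=C/CC=O)[C@@H]1[C@H](OC(=O)CC(C)C)/C=C(\COC(=O)CC(C)C)I | intermediate
22 | ten-membered carbinol, both C3 epimers (otherwise as the target) | C=C1C(=O)O[C@H]2C/C(C)=C/CC(O)/C(COC(=O)CC(C)C)=C/[C@@H](OC(=O)CC(C)C)[C@H]12 | intermediate
23 | ten-membered 3-oxo enone | C=C1C(=O)O[C@H]2C/C(C)=C/CC(=O)/C(COC(=O)CC(C)C)=C/[C@@H](OC(=O)CC(C)C)[C@H]12 | intermediate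
24 | (3R,6R,7R,8S)-3-hydroxy-6,15-bis(3-methylbutanoyloxy)germacra-1(10)E,4E,11(13)-trien-12,8-olide | C=C1C(=O)O[C@H]2C/C(C)=C/C[C@@H](O)/C(COC(=O)CC(C)C)=C/[C@@H](OC(=O)CC(C)C)[C@H]12 | target

**Summary**

Total step count: 18. Longest linear sequence: 18 steps (from 1; 5 and 9 enter as commercial partners).

Steps most likely to fail:

1. Step 9 (key step). The radical must close through the disfavoured ester rotamer, so premature reduction or oligomerisation can win. It can also attack the alkyne (5-exo-dig), lose facial selectivity at C7, or over-oxidise the remaining malonate C–H of the product. Fallback, from 10 back to 13, changing oxidative termination into atom transfer followed by ionic lactonisation: 10 is acylated with methyl malonyl chloride and pyridine to the mixed malonate F1. Iodination (I2, K2CO3) gives the iodomalonate F2. Iodine-atom-transfer 5-exo cyclisation (hexabutylditin, visible light, benzene, 80 °C) gives the iodo lactone F3 (lactone A with iodine on C8). Heating F3 in DMF closes lactone B by SN2 attack of the cis ester carbonyl on C8 with loss of iodomethane and gives 13; the C8 iodide epimers are expected to interconvert by iodide exchange, so closure should go through the less hindered exo arrangement.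

2. Step 16. The strained ten-membered ring may not close (oligomerisation), the β,γ-unsaturated aldehyde may isomerise into conjugation, or the alkenylchromium may eliminate. Fallback, from 21 directly to 23 by an acyl coupling instead of a carbonyl addition: Pinnick oxidation (NaClO2, NaH2PO4, 2-methylbut-2-ene) gives the acid F8. 2,2′-Dipyridyl disulfide and PPh3 give the S-2-pyridyl thioester F9. Nickel-catalysed reductive vinyl iodide–thioester coupling (NiBr2(dtbbpy), Cp2ZrCl2, Zn, DMI, high dilution) closes the ring to enone 23, which also removes the uncontrolled C3 carbinol from the sequence.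

3. Step 12. Hydroxide may open lactone B instead of A, the acyl group may migrate from O8 to O6 after decarboxylation, or both lactones may hydrolyse. Fallback, from 14 back to 18, opening lactone A while O6 is still propargylic (a much better leaving group) and carrying the methylene masked as an amine through the tin chemistry: 14 is treated with LiOH and then with CH2O and excess Me2NH to give the Mannich base F4 (lactone B with a CH2NMe2 group on C11, alkyne diol). Hydrostannation as in step 11 gives the C4 vinylstannane F5, and I2 gives the vinyl iodide F6. MeI gives the methiodide F7, and NaHCO3 eliminates trimethylamine to give 18.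

**Further compounds**

F1 | step 9 | methyl malonate (mixed diester) of 10 | CC(C)(C)[Si](C)(C)OCC#C[C@@H](OC(=O)CC(=O)OC)/C=C/C/C(C)=C/CCO[Si](c1ccccc1)(c1ccccc1)C(C)(C)C
F2 | step 9 | methyl iodomalonate of 10 | CC(C)(C)[Si](C)(C)OCC#C[C@@H](OC(=O)C(I)C(=O)OC)/C=C/C/C(C)=C/CCO[Si](c1ccccc1)(c1ccccc1)C(C)(C)C
F3 | step 9 | lactone A with iodine on C8 and a methyl ester on C11 | O=C1O[C@H](C#CCO[Si](C)(C)C(C)(C)C)[C@@H](C(I)C/C(C)=C/CCO[Si](c2ccccc2)(c2ccccc2)C(C)(C)C)C1C(=O)OC
F4 | step 12 | lactone B with CH2NMe2 on C11, alkyne, free C6–OH and C15–OH | CN(C)CC1C(=O)O[C@@H](C/C(C)=C/CCO[Si](c2ccccc2)(c2ccccc2)C(C)(C)C)[C@@H]1[C@H](O)C#CCO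
F5 | step 12 | C4-tributylstannyl alkene of F4 | CN(C)CC1C(=O)O[C@@H](C/C(C)=C/CCO[Si](c2ccccc2)(c2ccccc2)C(C)(C)C)[C@@H]1[C@H](O)/C=C(\CO)[Sn](CCCC)(CCCC)CCCC
F6 | step 12 | C4 vinyl iodide of F4 | CN(C)CC1C(=O)O[C@@H](C/C(C)=C/CCO[Si](c2ccccc2)(c2ccccc2)C(C)(C)C)[C@@H]1[C@H](O)/C=C(\CO)I
F7 | step 12 | trimethylammonium iodide (methiodide) of F6 | C[N+](C)(C)CC1C(=O)O[C@@H](C/C(C)=C/CCO[Si](c2ccccc2)(c2ccccc2)C(C)(C)C)[C@@H]1[C@H](O)/C=C(\CO)I.[I-]
F8 | step 16 | C3 carboxylic acid from 21 | C=C1C(=O)O[C@@H](C/C(C)=C/CC(=O)O)[C@@H]1[C@H](OC(=O)CC(C)C)/C=C(\COC(=O)CC(C)C)I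
F9 | step 16 | S-2-pyridyl thioester of F8 | C=C1C(=O)O[C@@H](C/C(C)=C/CC(=O)Sc2ccccn2)[C@@H]1[C@H](OC(=O)CC(C)C)/C=C(\COC(=O)CC(C)C)I
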